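The trap in this flask was to read the yield off the charges, which allow 80.0 % of target, while the reagent starts in the second phase and must cross before it meets substrate.

substrate 0.50 mM; reagent in the second phase 0.400 mM; time 15 s; volume of the second phase over the first 0.25

* target at 15 s, in percent of the substrate charged
* the change that raises the amount of target at 15 s, in percent of the substrate charged most ("none" if none brings more than 2 percentage points) (cedar / elm / none)
* amount of target at 15 s, in percent of the substrate charged, after elm

- a doubled species enters its step squared and goes two at a time
- in the second phase: reagent in the second phase; everything else is in the first
- charges count per volume of the first phase; a concentration in a rate is the amount of a species over the volume of its own phase; every rate counts per litre of the first phase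
- run time (flask): 15 s

    reagent in the reaction phase ⇌ reagent in the second phase, rate k1*([reagent in the reaction phase] - [reagent in the second phase]/K1) per volume of the first phase (K1 = 0.460, k1 = 0.0217 /s)
    substrate + reagent in the reaction phase → target (k2 = 153 /M/s)
    reagent in the reaction phase + target → over-reacted product (k3 = 428 /M/s)
    reagent in the reaction phase → decomposed reagent (k4 = 0.0751 /s)
    2 reagent in the reaction phase → homo dimer (k5 = 10.7 /M/s)
    substrate ⇌ dormant form (K6 = 0.345, k6 = 0.286 /s)

Substrate and dormant form relax with a half-life of 0.622 s, far shorter than the 15 s run, so I kept them at equilibrium, and the pair then reacts with a constant of 114 /M/s. Reagent leaves the second phase at 0.189 /s. In the reaction phase I let it be lost at 0.132 /s, by decomposition and by substrate held at its charge (pseudo-first-order), and I dropped back-transfer, the take by target and the homo dimer. These two first-order stages in series gave 0.234 for the reduced exposure: the time integral of reagent in the reaction phase up to the reading, multiplied by that constant. It counts the hits an average substrate has taken, so the unhit part of the pair is its negative exponential, 79.1 %.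

One number was not enough for target, which is attacked 3.76 times as fast as the pair (the selectivity factor). Consecutive first-order steps then gave 13.6 % of target. Elm doubles the reduced exposure and gave me 16.4 %. Cedar gave a reduced exposure of 0.272 and 14.6 %. Those gains, 2.8 percentage points and 1.00 point against a margin of 2 points, made me choose elm.

The forecast said 12.8 % of target, elm as the best change and 16.2 % after it: “Doubling the charge nearly doubles that exposure and beats faster transfer”. My target figure stood above its figure, with the same choice.

The simulation gave 13.0 % of target in the flask. The better change was elm, reaching 16.2 % with a gain of 3.2 points, more than the 0.91 points of cedar.

At 15.0 s the flask held 80.7 % as substrate and dormant form, against 79.1 % from the reduced exposure. For the neighbouring flask with 2.0 mM of substrate, the same reckoning gives a loss of 0.303 /s and a reduced exposure of 0.129. That means 87.9 % unhit and 9.54 % of target, in percent of that flask's own substrate. The simulated neighbouring flask held 88.9 % unhit and 8.93 % of target.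

The constants used here are made up; the run is a simulation.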